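**Retrosynthetic overview**

1. Target 18 ⇐ 17 (desilylation) ⇐ 16 (catalyst-controlled reduction of the C1 ketone) ⇐ 13 (acylation of O5, the former pyran oxygen) ⇐ 12 (hydration of a C1-aryl glycal).
2. Key disconnection: the bond between ring B C4 and chain C1, made from C1-metalated 3,4-di-O-TBS-L-fucal (an α-alkoxyvinyl metal, i.e. an acyl anion equivalent of the sugar's anomeric carbon) and heteroaryl triflate 6 by Negishi coupling.
3. C3, C4 and C5 come from L-fucose. The glycal ring oxygen singles out O5 for the myristate, so no hydroxyl-differentiation steps are needed; C1 is set last.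
4. Triflate 6 ⇐ oxazol-4(5H)-one 5 ⇐ acyl isocyanate + diazoalkane ⇐ amide 2 ⇐ acid 1.
5. Rings: ring A (terminal oxazole) and ring C (dihydropyran of L-fucal) are bought in; ring B (central oxazole) is built in step 2 and aromatised in step 3; ring C is opened in step 7. Chain numbering: C1 = carbon on ring B, C6 = CH3.

Assumption: 2-(oxazol-5-yl)acetic acid, 3,4-di-O-acetyl-L-fucal and tetradecanoyl chloride are taken as catalogue starting materials (the first two are not bulk-cheap).

**Route**

Step 1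
Reactants: 1 2-(1,3-oxazol-5-yl)acetic acid
Product: 2 2-(1,3-oxazol-5-yl)acetamide
Conditions: CDI, THF, rt; then NH3 (0.5 M in 1,4-dioxane), 0 °C to rt
Reagents that add atoms: ammonia, N
Why: acyl imidazolide formation followed by aminolysis (CDI amidation) is neutral and mild enough for a heteroarylacetic acid, and no stereocenter is involved.

Step 2
Reactants: 2 2-(1,3-oxazol-5-yl)acetamide
Product: 5 2-(1,3-oxazol-5-ylmethyl)-1,3-oxazol-4(5H)-one, via acyl isocyanate 3 (not isolated), via 5-silyl oxazolone 4 (not isolated)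
Conditions: (COCl)2, (CH2Cl)2, 0 to 70 °C; evaporate; TMSCHN2, CH2Cl2, 0 °C to rt; MeOH quench
Reagents that add atoms: oxalyl chloride, O=C(Cl)C(=O)Cl; trimethylsilyldiazomethane, C[Si](C)(C)C=[N+]=[N-]
Why: the Speziale reaction of the primary amide with oxalyl chloride gives the acyl isocyanate, the diazo carbon adds to the isocyanate carbon and the acyl oxygen closes ring B with loss of N2 (acyl isocyanate–diazoalkane oxazolone synthesis), and the C-silyl group is lost by protodesilylation in the methanol quench, leaving no stereocenter.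

Step 3
Reactants: 5 2-(1,3-oxazol-5-ylmethyl)-1,3-oxazol-4(5H)-one
Product: 6 2-(1,3-oxazol-5-ylmethyl)-1,3-oxazol-4-yl trifluoromethanesulfonate
Conditions: Tf2O, Et3N, CH2Cl2, −78 °C
Reagents that add atoms: triflic anhydride, O=S(=O)(OS(=O)(=O)C(F)(F)F)C(F)(F)F
Why: O-sulfonylation of the 4-hydroxyoxazole tautomer (enol triflation) aromatises ring B and gives the heteroaryl triflate electrophile, with no stereocenter involved.

Step 4
Reactants: 7 3,4-di-O-acetyl-L-fucal
Product: 9 3,4-di-O-TBS-L-fucal, via L-fucal 8 (not isolated)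
Conditions: K2CO3 (0.1 equiv), MeOH, rt; evaporate; TBSCl, imidazole, DMF, 60 °C
Reagents that add atoms: tert-butyldimethylsilyl chloride, CC(C)(C)[Si](C)(C)Cl
Why: base-catalysed transesterification (Zemplén-type deacetylation) then silylation of both secondary hydroxyls gives the base-stable bis-silyl ether needed for C1 lithiation, and the three L-fucose stereocenters (later C3, C4 and C5 of the chain) are carried through untouched.

Step 5
Reactants: 9 3,4-di-O-TBS-L-fucal; 6 2-(1,3-oxazol-5-ylmethyl)-1,3-oxazol-4-yl trifluoromethanesulfonate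
Product: 12 1-C-[2-(1,3-oxazol-5-ylmethyl)-1,3-oxazol-4-yl]-3,4-di-O-TBS-L-fucal, via 1-lithioglycal 10 (not isolated), via glycal zinc chloride 11 (not isolated)
Conditions: 9 (1.3 equiv), tBuLi (3 equiv), THF, −78 to 0 °C; ZnCl2, 0 °C to rt; then 6 (1.0 equiv), Pd(PPh3)4 (5 mol %), THF, 60 °C
Reagents that add atoms: none
Why: the C1–H of the glycal is the most acidic vinylic proton, so tBuLi gives the α-alkoxyvinyl anion (the anomeric carbon, normally an electrophile, used as a masked acyl anion), which after lithium-to-zinc exchange undergoes Negishi cross-coupling with the electrophilic oxazol-4-yl triflate under base-free conditions that spare the acidic CH2 and C2–H of the bis-oxazole, forming no stereocenter and leaving C3, C4 and C5 untouched.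

Step 6
Reactants: 12 1-C-[2-(1,3-oxazol-5-ylmethyl)-1,3-oxazol-4-yl]-3,4-di-O-TBS-L-fucal
Product: 13 1-C-[2-(1,3-oxazol-5-ylmethyl)-1,3-oxazol-4-yl]-2,6-dideoxy-3,4-di-O-TBS-L-lyxo-hexopyranose (cyclic hemiketal)
Conditions: PPTS (0.2 equiv), THF/H2O 9:1, rt
Reagents that add atoms: water, O
Why: acid-catalysed Markovnikov hydration of the aryl enol ether (C2 protonation, water capture of the oxocarbenium ion at C1) unmasks the acyl carbon at the ketone oxidation level while TBS ethers and oxazoles survive PPTS, and the anomeric centre formed is an inconsequential mixture.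

Step 7
Reactants: 13 1-C-[2-(1,3-oxazol-5-ylmethyl)-1,3-oxazol-4-yl]-2,6-dideoxy-3,4-di-O-TBS-L-lyxo-hexopyranose; 14 tetradecanoyl chloride
Product: 16 (5S)-5-tetradecanoyloxy-3,4-bis(TBS-oxy)-1-[2-(1,3-oxazol-5-ylmethyl)-1,3-oxazol-4-yl]hexan-1-one (L-lyxo keto ester), via open-chain hydroxy ketone 15 (not isolated)
Conditions: pyridine, DMAP (0.2 equiv), CH2Cl2, 0 °C to rt
Reagents that add atoms: none
Why: ring–chain tautomerism exposes the secondary C5–OH of the δ-hydroxy aryl ketone while the tertiary anomeric OH is too hindered to acylate, so DMAP-catalysed esterification drains the equilibrium to the open-chain keto ester, with O5 the only free hydroxyl because it was the glycal ring oxygen and C5 retaining its configuration because its C–O bond is never broken.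

Step 8
Reactants: 16 L-lyxo keto ester
Product: 17 (1R)-alcohol, the 3,4-bis-TBS ether of the target
Conditions: RuCl[(R,R)-TsDPEN](p-cymene) (2 mol %), HCO2H/Et3N 5:2, CH2Cl2, rt
Reagents that add atoms: none
Why: Noyori asymmetric transfer hydrogenation of the heteroaryl alkyl ketone with the (R,R)-catalyst delivers hydride to the face that gives the (R)-carbinol at C1 (same sense as acetophenone to (R)-1-phenylethanol, the oxazole taking the aryl position), catalyst control overriding the remote C3 centre while the ester, silyl ethers and oxazoles are inert.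

Step 9
Reactants: 17 (1R)-alcohol, the 3,4-bis-TBS ether of the target
Product: 18 (2S,3S,4S,6R)-3,4,6-trihydroxy-6-[2-(1,3-oxazol-5-ylmethyl)-1,3-oxazol-4-yl]hexan-2-yl tetradecanoate
Conditions: HF·pyridine, pyridine, THF, 0 °C to rt
Reagents that add atoms: none
Why: fluoride-mediated desilylation under a weakly acidic buffer removes both TBS ethers without the base-promoted O5-to-O4 acyl migration that basic fluoride sources would risk, and no stereocenter is touched.

**Compound list**

1 | 2-(1,3-oxazol-5-yl)acetic acid | OC(=O)Cc1cnco1 | starting material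
2 | 2-(1,3-oxazol-5-yl)acetamide | NC(=O)Cc1cnco1 | intermediate
3 | 2-(1,3-oxazol-5-yl)acetyl isocyanate | O=C=NC(=O)Cc1cnco1 | intermediate (not isolated)
4 | 2-(1,3-oxazol-5-ylmethyl)-5-(trimethylsilyl)-1,3-oxazol-4(5H)-one (racemic at C5) | O=C1N=C(Cc2cnco2)OC1[Si](C)(C)C | intermediate (not isolated)
5 | 2-(1,3-oxazol-5-ylmethyl)-1,3-oxazol-4(5H)-one | O=C1COC(Cc2cnco2)=N1 | intermediate
6 | 2-(1,3-oxazol-5-ylmethyl)-1,3-oxazol-4-yl trifluoromethanesulfonate | O=S(=O)(Oc1coc(Cc2cnco2)n1)C(F)(F)F | intermediate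
7 | 3,4-di-O-acetyl-L-fucal (1,5-anhydro-2,6-dideoxy-L-lyxo-hex-1-enitol diacetate) | C[C@@H]1OC=C[C@H](OC(C)=O)[C@@H]1OC(C)=O | starting material
8 | L-fucal ((2S,3S,4S)-2-methyl-3,4-dihydro-2H-pyran-3,4-diol) | C[C@@H]1OC=C[C@H](O)[C@@H]1O | intermediate (not isolated)
9 | 3,4-di-O-(tert-butyldimethylsilyl)-L-fucal | C[C@@H]1OC=C[C@H](O[Si](C)(C)C(C)(C)C)[C@@H]1O[Si](C)(C)C(C)(C)C | intermediate
10 | 1-lithio-3,4-di-O-TBS-L-fucal | C[C@@H]1OC([Li])=C[C@H](O[Si](C)(C)C(C)(C)C)[C@@H]1O[Si](C)(C)C(C)(C)C | intermediate (not isolated)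
11 | (3,4-di-O-TBS-L-fucal-1-yl)zinc chloride | C[C@@H]1OC([Zn]Cl)=C[C@H](O[Si](C)(C)C(C)(C)C)[C@@H]1O[Si](C)(C)C(C)(C)C | intermediate (not isolated)
12 | 1-C-[2-(1,3-oxazol-5-ylmethyl)-1,3-oxazol-4-yl]-3,4-di-O-TBS-L-fucal (C1-aryl glycal, C1=C2 enol ether) | C[C@@H]1OC(c2coc(Cc3cnco3)n2)=C[C@H](O[Si](C)(C)C(C)(C)C)[C@@H]1O[Si](C)(C)C(C)(C)C | intermediate
13 | 1-C-[2-(1,3-oxazol-5-ylmethyl)-1,3-oxazol-4-yl]-2,6-dideoxy-3,4-di-O-TBS-L-lyxo-hexopyranose (cyclic hemiketal, anomeric mixture, ring tautomer of 15) | C[C@@H]1OC(O)(c2coc(Cc3cnco3)n2)C[C@H](O[Si](C)(C)C(C)(C)C)[C@@H]1O[Si](C)(C)C(C)(C)C | intermediate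
14 | tetradecanoyl chloride (myristoyl chloride) | CCCCCCCCCCCCCC(=O)Cl | starting material
15 | open-chain tautomer of 13: (5S)-5-hydroxy-3,4-bis(TBS-oxy)-1-[2-(1,3-oxazol-5-ylmethyl)-1,3-oxazol-4-yl]hexan-1-one, C3–C5 arranged as in L-fucose | O[C@@H](C)[C@@H](O[Si](C)(C)C(C)(C)C)[C@@H](O[Si](C)(C)C(C)(C)C)CC(=O)c1coc(Cc2cnco2)n1 | intermediate (not isolated)
16 | C5 tetradecanoate of 15 (L-lyxo keto ester, C1 ketone) | CCCCCCCCCCCCCC(=O)O[C@@H](C)[C@@H](O[Si](C)(C)C(C)(C)C)[C@@H](O[Si](C)(C)C(C)(C)C)CC(=O)c1coc(Cc2cnco2)n1 | intermediate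
17 | (1R)-alcohol from 16; 3,4-bis-TBS ether of the target | CCCCCCCCCCCCCC(=O)O[C@@H](C)[C@@H](O[Si](C)(C)C(C)(C)C)[C@@H](O[Si](C)(C)C(C)(C)C)C[C@@H](O)c1coc(Cc2cnco2)n1 | intermediate
18 | (2S,3S,4S,6R)-3,4,6-trihydroxy-6-[2-(1,3-oxazol-5-ylmethyl)-1,3-oxazol-4-yl]hexan-2-yl tetradecanoate | CCCCCCCCCCCCCC(=O)O[C@@H](C)[C@@H](O)[C@@H](O)C[C@@H](O)c1coc(Cc2cnco2)n1 | target

**Step count and risks**

Total: 9 steps. Longest linear sequence: 8 steps (steps 1, 2, 3, 5, 6, 7, 8, 9, from 1 to 18); the sugar branch adds step 4 before the convergent step 5.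

The three steps most likely to fail:

Step 5 (Negishi coupling of the glycal zinc reagent with the triflate). The zinc reagent is made in the presence of by-products of excess tBuLi, and the oxazol-4-yl triflate is a sluggish partner for oxidative addition. The fallback sets out from 9: lithiate as before, quench with Bu3SnCl and isolate the stannane 1-(tributylstannyl)-3,4-di-O-TBS-L-fucal F1. Then carry out a Stille coupling of the purified stannane with 6 (Pd(PPh3)4, LiCl, CuI, 1,4-dioxane, 90 °C), which returns to the route at 12.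

Step 7 (acylation through the open-chain tautomer). If the hemiketal 13 does not open, or is acylated at the anomeric oxygen, the fallback sets out from 13 and reduces first. Transfer hydrogenation under the step 8 conditions gives the (1R)-1,5-diol F2. Selective silylation of the less hindered C1–OH (TESCl, imidazole, CH2Cl2, −40 °C) gives the 1-O-triethylsilyl ether F3. Acylation of the remaining C5–OH with 14 (pyridine, DMAP) gives the C5 tetradecanoate F4. Removal of all three silyl groups with HF·pyridine returns to the route at 18.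

Step 8 (catalyst-controlled reduction at C1). If the oxazole nitrogen inhibits the ruthenium catalyst or selectivity is poor, the fallback sets out from 16 and switches to substrate control. Desilylation with HF·pyridine gives the keto diol F5. Narasaka–Prasad reduction (Et2BOMe, NaBH4, THF/MeOH, −78 °C; AcOH quench) then uses the boron chelate of the free C3–OH to direct hydride to the 1,3-syn diol, which is 18 itself.

**Further compounds**

F1 | step 5 | 1-(tributylstannyl)-3,4-di-O-TBS-L-fucal | C[C@@H]1OC([Sn](CCCC)(CCCC)CCCC)=C[C@H](O[Si](C)(C)C(C)(C)C)[C@@H]1O[Si](C)(C)C(C)(C)C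
F2 | step 7 | (1R)-1,5-diol: (1R,5S)-3,4-bis(TBS-oxy)-1-[2-(1,3-oxazol-5-ylmethyl)-1,3-oxazol-4-yl]hexane-1,5-diol, L-lyxo at C3–C5 | O[C@@H](C)[C@@H](O[Si](C)(C)C(C)(C)C)[C@@H](O[Si](C)(C)C(C)(C)C)C[C@@H](O)c1coc(Cc2cnco2)n1
F3 | step 7 | 1-O-triethylsilyl ether of F2 | O[C@@H](C)[C@@H](O[Si](C)(C)C(C)(C)C)[C@@H](O[Si](C)(C)C(C)(C)C)C[C@@H](O[Si](CC)(CC)CC)c1coc(Cc2cnco2)n1
F4 | step 7 | C5 tetradecanoate of F3 | CCCCCCCCCCCCCC(=O)O[C@@H](C)[C@@H](O[Si](C)(C)C(C)(C)C)[C@@H](O[Si](C)(C)C(C)(C)C)C[C@@H](O[Si](CC)(CC)CC)c1coc(Cc2cnco2)n1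
F5 | step 8 | keto diol: 3,4-dihydroxy C1 ketone carrying the C5 tetradecanoate | CCCCCCCCCCCCCC(=O)O[C@@H](C)[C@@H](O)[C@@H](O)CC(=O)c1coc(Cc2cnco2)n1
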